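**Strategy.** Everything rests on cutting ring A (C1–C5, C10) at its unfunctionalised C2–C3 ethano unit, which lies between the C1 methylene on the angular C10 and the gem-dimethyl quaternary C4. In the key step this unit is inserted as a vinylphosphonium conjunctive reagent: the tertiary C4 radical, made by hydrogen-atom transfer to an isopropenyl group, adds to it (C3–C4), and the resulting ylide closes ring A by intramolecular Wittig reaction on a C1 aldehyde (C1=C2). The precursor is a monocyclic ring-B keto aldehyde obtained in three steps from (R)-carvone, which supplies C5, the isopropenyl (C4, C18, C19) and the C8 methyl. Singlet oxygen then installs 6α-O, and C9 is elaborated through a spiro-epoxide.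

Key step: step 4

Remark: labdane numbering (C1–C20) is used for all intermediates; the target is the 6α-acetoxy (equatorial), 8α-methyl, 9α-hydroxy isomer with trans ring fusion (5α-H, 10β-methyl), and (R)-(−)-carvone is taken as the commercial chiral source.

**Route**

Step 1
Reactants: 1 (R)-(−)-carvone; 2 iodomethane
Product: 3 (5R,6S)-2,6-dimethyl-5-(prop-1-en-2-yl)cyclohex-2-en-1-one (trans-6-methylcarvone; the minor epimer at the new centre is carried along)
Conditions: LiN(i-Pr)2 (LDA), THF, −78 °C; MeI, −78 to 0 °C
Reagents that add atoms: iodomethane, CI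
Why: Kinetic deprotonation at the α′ carbon (C10) gives the cross-conjugated lithium enolate, which is C-methylated (enolate alkylation); the configuration of the new centre is irrelevant because it is re-enolised in step 2.

Step 2
Reactants: 3 trans-6-methylcarvone; 4 formaldehyde (monomer from cracked paraformaldehyde)
Product: 5 (5S,6R)-6-(hydroxymethyl)-2,6-dimethyl-5-(prop-1-en-2-yl)cyclohex-2-en-1-one (CH2OH trans and CH3 cis to isopropenyl)
Conditions: LiN(i-Pr)2, THF, −78 °C; CH2O (g), −78 °C; AcOH quench
Reagents that add atoms: formaldehyde, C=O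
Why: The regenerated C10 enolate undergoes aldol addition to formaldehyde on the face anti to the neighbouring C5 isopropenyl group, so the quaternary centre should carry the hydroxymethyl (C1) trans and the methyl (C20) cis to isopropenyl; the cold acidic quench prevents retro-aldol loss.

Step 3
Reactants: 5 hydroxymethyl ketone
Product: 6 (1R,6S)-1,3-dimethyl-2-oxo-6-(prop-1-en-2-yl)cyclohex-3-ene-1-carbaldehyde (CHO trans to isopropenyl)
Conditions: Dess–Martin periodinane, CH2Cl2, 0 °C to rt
Reagents that add atoms: none
Why: Dess–Martin oxidation converts the neopentyl primary alcohol to the non-enolisable β-keto aldehyde under neutral conditions, avoiding retro-aldol cleavage and deformylation.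

Step 4
Reactants: 6 keto aldehyde; 7 vinyltriphenylphosphonium bromide
Product: 10 (4aS,8aS)-2,5,5,8a-tetramethyl-4a,5,6,8a-tetrahydronaphthalen-1(4H)-one (trans-fused dienone: C1=C2, C7=C8, C9 ketone, 5α-H, 10β-methyl), via phosphonium bromide 8 (not isolated), via phosphonium ylide 9 (not isolated)
Conditions: Fe(acac)3 (cat.), PhSiH3, EtOH/THF, 40 °C; evaporate; K2CO3, 18-crown-6, THF, 60 °C (one flask)
Reagents that add atoms: vinyltriphenylphosphonium bromide, C=C[P+](c1ccccc1)(c1ccccc1)c1ccccc1.[Br-]
Why: Proposed new method: Hydrogen-atom transfer from an iron hydride to the electron-rich isopropenyl group gives the tertiary C4 radical, which adds to the CH2 terminus of the vinylphosphonium salt (C3–C4 bond, quaternary C4); the α-phosphonio radical is reduced by divalent iron and protonated to salt 8, and carbonate then regenerates ylide 9, which closes ring A on the C1 aldehyde (C1=C2 bond) with loss of Ph3PO. The closest known reaction types are the metal-hydride HAT-initiated Giese addition of alkene-derived tertiary radicals to electron-poor alkenes and the radical conjunctive olefination in which alkyl radicals add to vinylphosphonium salts and the derived ylides undergo Wittig olefination, together with the Schweizer-type intramolecular Wittig annulation. Ring A is closed by a six-membered intramolecular Wittig olefination (ylide carbon C2 attacks the exocyclic aldehyde carbon C1, 6-exo-trig type), which can only give the cis ring alkene. No new stereocentre results, since C4 carries two methyl groups, and the trans ring fusion is carried over from the C5/C10 configuration of 6, whose isopropenyl and formyl groups are trans-diequatorial. The step needs hydrogen-atom transfer at the 1,1-disubstituted isopropenyl alkene instead of the electron-poor enone alkene, which the polarity preference of the metal hydride should secure, and ylide attack on the aldehyde instead of the C9 ketone, which the higher electrophilicity of the aldehyde and the bridgehead alkene required by the ketone pathway should secure.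

Step 5
Reactants: 10 dienone; 11 trimethylsilyl trifluoromethanesulfonate
Product: 12 trimethylsilyl dienol ether of 10 (ring-B 1,3-diene C6=C7–C8=C9 with OSiMe3 on C9; C1=C2 retained; used crude)
Conditions: Me3SiOTf, Et3N, CH2Cl2, 0 °C
Reagents that add atoms: trimethylsilyl trifluoromethanesulfonate, C[Si](C)(C)OS(=O)(=O)C(F)(F)F
Why: Soft enolisation with silyl triflate and amine: with C10 quaternary only γ-deprotonation at C6 is possible, which should give the linear 2-silyloxy-1,3-diene in ring B (silyl dienol ether formation).

Step 6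
Reactants: 12 silyl dienol ether; 13 dioxygen
Product: 15 6α-hydroxy dienone (6α-OH, C7=C8–C9=O enone, C1=C2, 5α-H, 10β-methyl), via silyloxy endoperoxide 14 (not isolated)
Conditions: O2, tetraphenylporphyrin (cat.), visible light, CH2Cl2, −78 °C; PPh3, −78 °C to rt; 1 M HCl, THF, 0 °C
Reagents that add atoms: dioxygen, O=O
Why: Singlet-oxygen [4+2] cycloaddition to the cisoid ring-B silyloxy diene should occur on the α face, because the β face is screened by the C10 methyl beside C9 and the 4β-methyl above C6; phosphine reduction of the peroxide and collapse of the C9 silyl hemiketal then leave the enone and the 6α-hydroxyl (C6 set by this facial choice).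

Step 7
Reactants: 15 6α-hydroxy dienone
Product: 17 6α-hydroxy-8α-methyl-9-ketone (trans-decalin, 4,4,8α,10β-tetramethyl, 5α-H), via 8β-methyl epimer 16 (not isolated)
Conditions: H2 (1 atm), Pd/C, EtOAc, rt; filter; NaOMe (cat.), MeOH, rt
Reagents that add atoms: none
Why: Catalytic hydrogenation saturates the ring-A alkene and the enone C=C, and methoxide then equilibrates C8 through the C9 enolate to the equatorial 8α-methyl ketone, which avoids the 1,3-diaxial contact of an 8β-methyl with the C10 methyl (thermodynamic control at C8).

Step 8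
Reactants: 17 hydroxy ketone; 18 methyltriphenylphosphonium bromide
Product: 19 6α-hydroxy-9-methylene compound (exocyclic C9=C11H2)
Conditions: Ph3PCH3Br, t-BuOK (excess), toluene, 90 °C
Reagents that add atoms: methyltriphenylphosphonium bromide, C[P+](c1ccccc1)(c1ccccc1)c1ccccc1.[Br-]
Why: Wittig methylenation with an excess of the non-stabilised ylide at raised temperature should convert the hindered C9 ketone to the exocyclic alkene, while C8 stays at its thermodynamic configuration under the basic conditions.

Step 9
Reactants: 19 exocyclic alkene; 20 3-chloroperoxybenzoic acid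
Product: 21 9α,11-epoxide (spiro-oxirane at C9, oxygen α-axial, CH2 β-equatorial; 6α-OH)
Conditions: mCPBA, CH2Cl2, 0 °C
Reagents that add atoms: 3-chloroperoxybenzoic acid, OOC(=O)c1cccc(Cl)c1
Why: Prilezhaev epoxidation of the exocyclic alkene should take the axial α trajectory, anti to the axial C10 methyl on the neighbouring carbon, so that the epoxide oxygen becomes the future 9α-hydroxyl.

Step 10
Reactants: 21 spiro-epoxide; 22 trimethylsulfonium iodide
Product: 23 6α,9α-diol with 9β-vinyl group (C11=C12)
Conditions: Me3SI (excess), n-BuLi, THF, −10 °C to rt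
Reagents that add atoms: trimethylsulfonium iodide, C[S+](C)C.[I-]
Why: Epoxide-to-allylic-alcohol homologation with excess dimethylsulfonium methylide: SN2 opening at the CH2 terminus followed by ylide-mediated β-elimination of dimethyl sulfide should give the vinyl carbinol without touching the C9–O bond.

Step 11
Reactants: 23 vinyl carbinol; 24 9-borabicyclo[3.3.1]nonane (9-BBN); 25 3-bromofuran-2(5H)-one
Product: 27 6α,9α-dihydroxy-labd-13-en-16,15-olide (8α-methyl), via B-alkyl-9-BBN 26 (not isolated)
Conditions: 9-BBN (excess), THF, rt to 50 °C; then 25, Pd(dppf)Cl2 (cat.), AsPh3, Cs2CO3, DMF/H2O, rt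
Reagents that add atoms: 3-bromofuran-2(5H)-one, O=C1OCC=C1Br
Why: Anti-Markovnikov hydroboration of the only alkene with 9-BBN and B-alkyl Suzuki–Miyaura coupling of the primary alkylborane with the α-bromobutenolide should join C12 to C13; no stereocentre is affected.

Step 12
Reactants: 27 diol butenolide; 28 acetic anhydride
Product: 29 (5S,6S,8R,9R,10S)-6α-acetoxy-9α-hydroxy-labd-13-en-16,15-olide (target)
Conditions: Ac2O, pyridine, DMAP (cat.), CH2Cl2, 0 °C to rt
Reagents that add atoms: acetic anhydride, CC(=O)OC(C)=O
Why: Acetylation under nucleophilic catalysis should be selective for the secondary equatorial C6 hydroxyl, the tertiary axial C9 hydroxyl being too hindered to react.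

**Compound list**

1 | (R)-(−)-carvone | C1C=C(C)C(=O)C[C@@H]1C(C)=C | starting material
2 | iodomethane | CI | starting material
3 | (5R,6S)-2,6-dimethyl-5-(prop-1-en-2-yl)cyclohex-2-en-1-one | C1C=C(C)C(=O)[C@@H](C)[C@@H]1C(C)=C | intermediate
4 | formaldehyde | C=O | starting material
5 | (5S,6R)-6-(hydroxymethyl)-2,6-dimethyl-5-(prop-1-en-2-yl)cyclohex-2-en-1-one | C1C=C(C)C(=O)[C@@](C)(CO)[C@@H]1C(C)=C | intermediate
6 | (1R,6S)-1,3-dimethyl-2-oxo-6-(prop-1-en-2-yl)cyclohex-3-ene-1-carbaldehyde | C1C=C(C)C(=O)[C@@](C)(C=O)[C@@H]1C(C)=C | intermediate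
7 | vinyltriphenylphosphonium bromide | C=C[P+](c1ccccc1)(c1ccccc1)c1ccccc1.[Br-] | starting material
8 | phosphonium bromide (Giese adduct of 6 at C4, PPh3+ on C2) | C1C=C(C)C(=O)[C@@](C)(C=O)[C@@H]1C(C)(C)CC[P+](c1ccccc1)(c1ccccc1)c1ccccc1.[Br-] | intermediate
9 | phosphonium ylide derived from 8 | C1C=C(C)C(=O)[C@@](C)(C=O)[C@@H]1C(C)(C)CC=P(c1ccccc1)(c1ccccc1)c1ccccc1 | intermediate
10 | (4aS,8aS)-2,5,5,8a-tetramethyl-4a,5,6,8a-tetrahydronaphthalen-1(4H)-one | C1C=C(C)C(=O)[C@@]2(C)C=CCC(C)(C)[C@H]12 | intermediate
11 | trimethylsilyl trifluoromethanesulfonate | C[Si](C)(C)OS(=O)(=O)C(F)(F)F | starting material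
12 | trimethylsilyl dienol ether of 10 (C6=C7–C8=C9–OSiMe3) | C1=CC(C)=C(O[Si](C)(C)C)[C@@]2(C)C=CCC(C)(C)[C@H]12 | intermediate
13 | dioxygen | O=O | starting material
14 | 6α,9α-epidioxy-9β-(trimethylsilyloxy) adduct of 12 | O3[C@H]1C=C(C)[C@](O3)(O[Si](C)(C)C)[C@@]2(C)C=CCC(C)(C)[C@H]12 | intermediate
15 | 6α-hydroxy dienone (C7=C8–C9=O, C1=C2) | O[C@H]1C=C(C)C(=O)[C@@]2(C)C=CCC(C)(C)[C@H]12 | intermediate
16 | 6α-hydroxy-8β-methyl-9-ketone (kinetic C8 epimer) | O[C@H]1C[C@H](C)C(=O)[C@@]2(C)CCCC(C)(C)[C@H]12 | intermediate
17 | 6α-hydroxy-8α-methyl-9-ketone | O[C@H]1C[C@@H](C)C(=O)[C@@]2(C)CCCC(C)(C)[C@H]12 | intermediate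
18 | methyltriphenylphosphonium bromide | C[P+](c1ccccc1)(c1ccccc1)c1ccccc1.[Br-] | starting material
19 | 6α-hydroxy-9-methylene compound | O[C@H]1C[C@@H](C)C(=C)[C@@]2(C)CCCC(C)(C)[C@H]12 | intermediate
20 | 3-chloroperoxybenzoic acid | OOC(=O)c1cccc(Cl)c1 | starting material
21 | 9α,11-epoxide (6α-OH) | O[C@H]1C[C@@H](C)[C@]3(CO3)[C@@]2(C)CCCC(C)(C)[C@H]12 | intermediate
22 | trimethylsulfonium iodide | C[S+](C)C.[I-] | starting material
23 | 9β-vinyl-6α,9α-diol | O[C@H]1C[C@@H](C)[C@](O)(C=C)[C@@]2(C)CCCC(C)(C)[C@H]12 | intermediate
24 | 9-borabicyclo[3.3.1]nonane | B1C2CCCC1CCC2 | starting material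
25 | 3-bromofuran-2(5H)-one | O=C1OCC=C1Br | starting material
26 | B-alkyl-9-BBN (boron on C12) | O[C@H]1C[C@@H](C)[C@](O)(CCB3C4CCCC3CCC4)[C@@]2(C)CCCC(C)(C)[C@H]12 | intermediate
27 | 6α,9α-dihydroxy-labd-13-en-16,15-olide | O[C@H]1C[C@@H](C)[C@](O)(CCC2=CCOC2=O)[C@@]2(C)CCCC(C)(C)[C@H]12 | intermediate
28 | acetic anhydride | CC(=O)OC(C)=O | starting material
29 | (5S,6S,8R,9R,10S)-6α-acetoxy-9α-hydroxy-labd-13-en-16,15-olide | CC(=O)O[C@H]1C[C@@H](C)[C@](O)(CCC2=CCOC2=O)[C@@]2(C)CCCC(C)(C)[C@H]12 | target

**Step count and risks**

Total step count: 12. Longest linear sequence: 12 steps (fully linear from 1).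

Steps most likely to fail:

1. Step 4 (Proposed new method). The tertiary radical or the vinylphosphonium salt may be reduced before the C–C bond forms, the ylide may fail to close on the hindered aldehyde, or base may cleave the formyl group from the β-keto aldehyde. The fallback sets out from 6 and comes back at 10 with known chemistry. The established metal-hydride HAT-initiated radical conjugate addition–aldol annulation of 6 with acrolein (Fe(acac)3, PhSiH3, EtOH/ethylene glycol) would form the same C3–C4 and C1–C2 bonds and give the ring-A hydroxy aldehyde F1. Acid-catalysed dehydration (TsOH cat., benzene, reflux) would give the enal F2. Decarbonylation with stoichiometric RhCl(PPh3)3 in hot toluene would then deliver dienone 10.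

2. Step 11. Transmetalation of the alkylborane chelated by the neighbouring alkoxide may be slow, and the bromobutenolide may decompose under base before coupling. The fallback sets out from 23 and comes back at 27. The alkylborane 26 is iodinated (I2, NaOMe, MeOH) to the primary iodide F4. Alkylation of the sodium enolate of 3-(phenylthio)dihydrofuran-2(3H)-one (NaH, DMF), which is too weakly basic to deprotonate the free hydroxyls, gives the α-phenylthio lactone F5. Oxidation at sulfur (mCPBA, −78 °C) gives the sulfoxide F6, and thermal syn-elimination (toluene, 110 °C) gives the endocyclic butenolide 27.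

3. Step 8. Ylide addition to the ketone flanked by the quaternary C10 and the tertiary C8 may be blocked sterically or diverted into enolisation. The fallback sets out from 17 and comes back at 19 by Peterson olefination. The small, non-basic organocerium reagent from Me3SiCH2Li and CeCl3 (THF, −78 °C) adds to the ketone to give the β-hydroxysilane F3 (either C9 epimer serves). KH in THF then induces syn-elimination to the exocyclic alkene 19.

Further compounds
F1 | step 4 | ring-A hydroxy aldehyde (C1–OH, C2–CHO; diastereomer mixture) | C1C=C(C)C(=O)[C@@]2(C)C(O)C(C=O)CC(C)(C)[C@H]12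
F2 | step 4 | ring-A enal (C1=C2–CHO) | C1C=C(C)C(=O)[C@@]2(C)C=C(C=O)CC(C)(C)[C@H]12
F3 | step 8 | β-hydroxysilane (9-hydroxy-9-(trimethylsilylmethyl), 6α-OH) | O[C@H]1C[C@@H](C)[C@@](O)(C[Si](C)(C)C)[C@@]2(C)CCCC(C)(C)[C@H]12
F4 | step 11 | primary iodide (iodine on C12; 6α,9α-diol) | O[C@H]1C[C@@H](C)[C@](O)(CCI)[C@@]2(C)CCCC(C)(C)[C@H]12
F5 | step 11 | α-alkyl-α-(phenylthio)-γ-butyrolactone | O[C@H]1C[C@@H](C)[C@](O)(CCC2(Sc3ccccc3)CCOC2=O)[C@@]2(C)CCCC(C)(C)[C@H]12
F6 | step 11 | α-alkyl-α-(phenylsulfinyl)-γ-butyrolactone | O[C@H]1C[C@@H](C)[C@](O)(CCC2(S(=O)c3ccccc3)CCOC2=O)[C@@]2(C)CCCC(C)(C)[C@H]12
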